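**Strategy.** Ring A, the pentasubstituted 3-methoxyphenol core (C1 carrying the CH2CH2 bridge, C2–H, C3–OMe, C4–CH2Ar, C5–OH, C6–CH2Ar), is cut into a four-carbon and a two-carbon piece: C5, C6, C1 and C2 come from a cyclobutenone, C3 and C4 from a 1-methoxyalkyne. One thermal cascade (ring opening to a vinylketene, [2+2] addition, second ring opening, 6π closure) forms C5–C4 and C3–C2, closes ring A and places all five substituents without any aromatic substitution. The precursors are a racemic cyclobutenone carrying the arylethyl chain on its alkene carbon and a 4-benzyloxybenzyl group on its sp3 carbon, and a benzylic methyl ynol ether; both outer phenols travel as benzyl ethers.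

Key step: step 6

Assumption: the target has no stereocentre, stereogenic axis or stereogenic double bond, so it is one achiral compound and needs no enantiocontrol; the only stereocentre on the way (C4 of the cyclobutenone) is carried racemic and is destroyed in the key step.

**Route**

Step 1
Reactants: 1 3-(4-hydroxyphenyl)propanoic acid
Product: 2 3-[4-(benzyloxy)phenyl]propanoic acid
Conditions: BnBr (1.2 equiv), NaOH (2.5 equiv), EtOH/H2O, reflux; then aq HCl
Reagents that add atoms: benzyl bromide, BrCc1ccccc1
Why: Williamson ether synthesis on the dianion: in hot aqueous-ethanolic NaOH the phenoxide is by far the better nucleophile for benzyl bromide than the carboxylate, and any benzyl ester formed is saponified in the same medium before acidification.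

Step 2
Reactants: 2 3-[4-(benzyloxy)phenyl]propanoic acid
Product: 4 3-[4-(benzyloxy)phenyl]-N,N-dimethylpropanamide, via acyl imidazole 3 (not isolated)
Conditions: CDI, THF, rt; then Me2NH (2 M in THF), rt
Reagents that add atoms: dimethylamine, CNC
Why: Amide formation by CDI activation: the acid is converted into the acyl imidazole, which dimethylamine opens at room temperature while the aryl benzyl ether is untouched.

Step 3
Reactants: 5 3-methoxybenzyl bromide; 6 trimethyl(prop-1-yn-1-yl)silane
Product: 9 1-(but-3-yn-1-yl)-3-methoxybenzene, via lithiated silylpropyne 7 (not isolated), via silylated alkyne 8 (not isolated)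
Conditions: n-BuLi, THF, −78 °C; then 5, −78 °C→rt; then MeOH, K2CO3 (cat.), rt
Reagents that add atoms: none
Why: Propargylic lithiation of 1-(trimethylsilyl)propyne and SN2 alkylation at the benzylic bromide (the silyl group blocks the acetylenic terminus and favours the propargyl over the allenyl product), followed by base-catalysed methanolysis of the C(sp)–Si bond in the same flask.

Step 4
Reactants: 4 3-[4-(benzyloxy)phenyl]-N,N-dimethylpropanamide; 9 1-(but-3-yn-1-yl)-3-methoxybenzene
Product: 12 4-[4-(benzyloxy)benzyl]-3-[2-(3-methoxyphenyl)ethyl]cyclobut-2-en-1-one (racemic), via keteniminium triflate 10 (not isolated), via cyclobuteniminium triflate 11 (not isolated)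
Conditions: Tf2O, 2,4,6-collidine, 9 (1.5 equiv), ClCH2CH2Cl, −20 °C→reflux; then H2O, aq NaHCO3, rt
Reagents that add atoms: water, O
Why: Ghosez keteniminium–alkyne [2+2] cycloaddition: Tf2O/collidine converts the tertiary amide into the keteniminium ion, whose electrophilic central carbon bonds to the unsubstituted alkyne carbon while positive charge builds up on the substituted one, so the chain of 9 ends up at C3 and the amide α-substituent at C4, and aqueous hydrolysis of the cyclobuteniminium salt frees the enone; the C4 stereocentre forms racemic, which is intended.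

Step 5
Reactants: 13 2-chloro-1,1-dimethoxyethane (chloroacetaldehyde dimethyl acetal); 14 1-(benzyloxy)-4-(chloromethyl)benzene (4-(benzyloxy)benzyl chloride)
Product: 16 1-(benzyloxy)-4-(3-methoxyprop-2-yn-1-yl)benzene, via lithium methoxyacetylide 15 (not isolated)
Conditions: LiNEt2 (3.0 equiv; from Et2NH, n-BuLi), THF, 0 °C; then 14, DMPU, NaI (cat.), −20 °C→rt
Reagents that add atoms: none
Why: One-flask ynol ether synthesis: three equivalents of lithium amide take the chloroacetal through two eliminations and a deprotonation to lithium methoxyacetylide, which is alkylated (SN2, DMPU and iodide assistance) at the activated benzylic chloride; no excess of amide base is used, so that the benzylic propargylic CH2 of the product is not isomerised to an allene.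

Step 6
Reactants: 12 4-[4-(benzyloxy)benzyl]-3-[2-(3-methoxyphenyl)ethyl]cyclobut-2-en-1-one; 16 1-(benzyloxy)-4-(3-methoxyprop-2-yn-1-yl)benzene
Product: 21 2,6-bis[4-(benzyloxy)benzyl]-3-methoxy-5-[2-(3-methoxyphenyl)ethyl]phenol, via vinylketene 17 (not isolated), via alkenylcyclobutenone 18 (not isolated), via dienylketene 19 (not isolated), via cyclohexadienone 20 (not isolated)
Conditions: 16 (1.5 equiv), PhMe (degassed), 80 °C then 110 °C, sealed tube
Reagents that add atoms: none
Why: On heating, 12 undergoes conrotatory 4π electrocyclic opening of its C(=O)–C4 bond (the arylmethyl group turning outward) to vinylketene 17, whose ketene C=C adds to the electron-rich triple bond of 16 in a [2+2] cycloaddition to give 18; a second 4π opening gives dienylketene 19, which closes by 6π electrocyclisation to dienone 20 and tautomerises to phenol 21. The closest known reaction is the Danheiser benzannulation of cyclobutenones with alkoxyalkynes, which gives 3-alkoxyphenols in this way. Ring A is closed by the thermally allowed disrotatory 6π electrocyclisation, which re-forms the C5–C6 bond between the former carbonyl carbon and the former sp3 carbon of 12 after the [2+2] step has made C5–C4 and C3–C2. No stereocentre is created in the product: the stereocentre of racemic 12 is lost in the first ring opening and those of 18 and 20 disappear on the way to the arene. The one selectivity needed is the orientation of the [2+2] step, secured by the polarisation of the ynol ether, whose oxygen makes the arylmethyl-bearing carbon the nucleophilic terminus that bonds to the electrophilic ketene carbonyl carbon, so that OMe comes out meta to OH with the benzyl group between them. An excess of 16 is used so that capture of 17 outruns its self-reaction.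

Step 7
Reactants: 21 2,6-bis[4-(benzyloxy)benzyl]-3-methoxy-5-[2-(3-methoxyphenyl)ethyl]phenol
Product: 22 2,6-bis(4-hydroxybenzyl)-3-methoxy-5-[2-(3-methoxyphenyl)ethyl]phenol
Conditions: H2 (1 atm), 10% Pd/C, EtOAc/MeOH, rt
Reagents that add atoms: none
Why: Catalytic hydrogenolysis of the two aryl benzyl ethers; the diarylmethane and bibenzyl C–C bonds, the two methyl ethers and the arene rings are inert under these mild conditions, and no stereocentre is involved.

**Compound list**

1 | 3-(4-hydroxyphenyl)propanoic acid | O=C(O)CCc1ccc(O)cc1 | starting material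
2 | 3-[4-(benzyloxy)phenyl]propanoic acid | O=C(O)CCc1ccc(OCc2ccccc2)cc1 | intermediate
3 | 3-[4-(benzyloxy)phenyl]-1-(1H-imidazol-1-yl)propan-1-one | O=C(CCc1ccc(OCc2ccccc2)cc1)n1ccnc1 | intermediate (not isolated)
4 | 3-[4-(benzyloxy)phenyl]-N,N-dimethylpropanamide | CN(C)C(=O)CCc1ccc(OCc2ccccc2)cc1 | intermediate
5 | 1-(bromomethyl)-3-methoxybenzene (3-methoxybenzyl bromide) | COc1cccc(CBr)c1 | starting material
6 | trimethyl(prop-1-yn-1-yl)silane | CC#C[Si](C)(C)C | starting material
7 | [3-(trimethylsilyl)prop-2-yn-1-yl]lithium | [Li]CC#C[Si](C)(C)C | intermediate (not isolated)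
8 | [4-(3-methoxyphenyl)but-1-yn-1-yl]trimethylsilane | COc1cccc(CCC#C[Si](C)(C)C)c1 | intermediate (not isolated)
9 | 1-(but-3-yn-1-yl)-3-methoxybenzene | C#CCCc1cccc(OC)c1 | intermediate
10 | N-{3-[4-(benzyloxy)phenyl]prop-1-en-1-ylidene}-N-methylmethanaminium trifluoromethanesulfonate (keteniminium triflate) | C[N+](C)=C=CCc1ccc(OCc2ccccc2)cc1.[O-]S(=O)(=O)C(F)(F)F | intermediate (not isolated)
11 | N-{4-[4-(benzyloxy)benzyl]-3-[2-(3-methoxyphenyl)ethyl]cyclobut-2-en-1-ylidene}-N-methylmethanaminium trifluoromethanesulfonate (racemic) | C[N+](C)=C1C=C(CCc2cccc(OC)c2)C1Cc1ccc(OCc2ccccc2)cc1.[O-]S(=O)(=O)C(F)(F)F | intermediate (not isolated)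
12 | 4-[4-(benzyloxy)benzyl]-3-[2-(3-methoxyphenyl)ethyl]cyclobut-2-en-1-one (racemic) | O=C1C=C(CCc2cccc(OC)c2)C1Cc1ccc(OCc2ccccc2)cc1 | intermediate
13 | 2-chloro-1,1-dimethoxyethane | COC(CCl)OC | starting material
14 | 1-(benzyloxy)-4-(chloromethyl)benzene | ClCc1ccc(OCc2ccccc2)cc1 | starting material
15 | (methoxyethynyl)lithium | [Li]C#COC | intermediate (not isolated)
16 | 1-(benzyloxy)-4-(3-methoxyprop-2-yn-1-yl)benzene | COC#CCc1ccc(OCc2ccccc2)cc1 | intermediate
17 | (3E)-5-[4-(benzyloxy)phenyl]-3-[2-(3-methoxyphenyl)ethyl]penta-1,3-dien-1-one (vinylketene; expected geometry) | O=C=C/C(CCc1cccc(OC)c1)=C/Cc1ccc(OCc2ccccc2)cc1 | intermediate (not isolated)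
18 | 2-[4-(benzyloxy)benzyl]-4-{(2E)-1-[4-(benzyloxy)phenyl]-5-(3-methoxyphenyl)pent-2-en-3-yl}-3-methoxycyclobut-2-en-1-one (racemic) | O=C1C(Cc2ccc(OCc3ccccc3)cc2)=C(OC)C1/C(CCc2cccc(OC)c2)=C/Cc2ccc(OCc3ccccc3)cc2 | intermediate (not isolated)
19 | (3E,5E)-2-[4-(benzyloxy)benzyl]-7-[4-(benzyloxy)phenyl]-3-methoxy-5-[2-(3-methoxyphenyl)ethyl]hepta-1,3,5-trien-1-one (dienylketene; the geometry that can cyclise) | O=C=C(Cc1ccc(OCc2ccccc2)cc1)/C(OC)=C\C(CCc1cccc(OC)c1)=C\Cc1ccc(OCc2ccccc2)cc1 | intermediate (not isolated)
20 | 2,6-bis[4-(benzyloxy)benzyl]-3-methoxy-5-[2-(3-methoxyphenyl)ethyl]cyclohexa-2,4-dien-1-one (racemic) | O=C1C(Cc2ccc(OCc3ccccc3)cc2)=C(OC)C=C(CCc2cccc(OC)c2)C1Cc1ccc(OCc2ccccc2)cc1 | intermediate (not isolated)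
21 | 2,6-bis[4-(benzyloxy)benzyl]-3-methoxy-5-[2-(3-methoxyphenyl)ethyl]phenol | COc1cccc(CCc2cc(OC)c(Cc3ccc(OCc4ccccc4)cc3)c(O)c2Cc2ccc(OCc3ccccc3)cc2)c1 | intermediate
22 | 2,6-bis(4-hydroxybenzyl)-3-methoxy-5-[2-(3-methoxyphenyl)ethyl]phenol | COc1cccc(CCc2cc(OC)c(Cc3ccc(O)cc3)c(O)c2Cc2ccc(O)cc2)c1 | target

**Totals**

Total step count: 7. Longest linear sequence: 5 steps (steps 1, 2, 4, 6, 7).

**Steps most likely to fail**

1. Step 6. The bimolecular ketene–alkyne cycloaddition may be too slow to compete with self-addition of the vinylketene and with acylation of the phenol already formed, or the ynol ether may be lost to thermal side reactions before it is captured. The fallback runs the same benzannulation with a silyl ynol ether, a stronger and thermally sturdier ketenophile, and introduces the methyl group afterwards. It sets out from 14 and 12 and comes back to the route at 22.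
   - Copper-catalysed coupling of 14 with ethynylmagnesium bromide would give 1-(benzyloxy)-4-(prop-2-yn-1-yl)benzene F1.
   - Deprotonation with n-BuLi, oxidation of the acetylide to the lithium ynolate with lithium tert-butyl peroxide and O-silylation with TIPSOTf would give ({3-[4-(benzyloxy)phenyl]prop-1-yn-1-yl}oxy)tri(propan-2-yl)silane F2.
   - Heating F2 with 12 in toluene at 80 °C should give, by the same bond formations, 2,6-bis[4-(benzyloxy)benzyl]-5-[2-(3-methoxyphenyl)ethyl]-3-{[tri(propan-2-yl)silyl]oxy}phenol F3.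
   - Benzylation of the free C5 hydroxyl (BnBr, Cs2CO3, DMF) would give {3-(benzyloxy)-2,4-bis[4-(benzyloxy)benzyl]-5-[2-(3-methoxyphenyl)ethyl]phenoxy}tri(propan-2-yl)silane F4.
   - TBAF in THF would free 3-(benzyloxy)-2,4-bis[4-(benzyloxy)benzyl]-5-[2-(3-methoxyphenyl)ethyl]phenol F5.
   - MeI/K2CO3 in DMF would give 3-(benzyloxy)-2,4-bis[4-(benzyloxy)benzyl]-1-methoxy-5-[2-(3-methoxyphenyl)ethyl]benzene F6.
   - Hydrogenolysis under the conditions of step 7 would then remove the three benzyl groups and give 22.

2. Step 4. The keteniminium ion or the cyclobuteniminium salt may be intercepted by the electron-rich arene rings (Friedel–Crafts-type attack), or the alkyne may oligomerise under the cationic conditions before the cycloaddition is complete. The fallback builds the four-membered ring from a ketene and ethoxyacetylene and brings in the arylethyl chain as a nucleophile. It sets out from 2 and comes back to the route at 12.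
   - Oxalyl chloride with catalytic DMF would convert 2 into 3-[4-(benzyloxy)phenyl]propanoyl chloride F7.
   - Slow addition of Et3N in the presence of commercial ethoxyacetylene would generate the aldoketene 3-[4-(benzyloxy)phenyl]prop-1-en-1-one F8, which is trapped by [2+2] cycloaddition as 4-[4-(benzyloxy)benzyl]-3-ethoxycyclobut-2-en-1-one F9.
   - 1,2-Addition of [2-(3-methoxyphenyl)ethyl]magnesium bromide F10 (from commercial 1-(2-bromoethyl)-3-methoxybenzene and Mg) would give 4-[4-(benzyloxy)benzyl]-3-ethoxy-1-[2-(3-methoxyphenyl)ethyl]cyclobut-2-en-1-ol F11 as a mixture of diastereomers.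
   - Dilute HCl would hydrolyse the enol ether with allylic transposition of the carbonyl group and give 12.

3. Step 5. Substitution at the benzylic chloride may be slow compared with base-induced propargyl-to-allenyl isomerisation of the product and with decay of the acetylide in the strongly basic, polar medium. The fallback replaces the SN2 alkylation by a palladium-catalysed cross-coupling of a far less basic zinc acetylide. It sets out from 15 and 14 and comes back to the route at 16.
   - Transmetalation of 15 with ZnCl2 in THF would give chloro(methoxyethynyl)zinc F12.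
   - Negishi benzyl–alkynyl coupling of F12 with 14 (PdCl2(DPEphos) cat., THF, rt) should give 16.

**Further compounds**

F1 | step 6 | 1-(benzyloxy)-4-(prop-2-yn-1-yl)benzene | C#CCc1ccc(OCc2ccccc2)cc1
F2 | step 6 | ({3-[4-(benzyloxy)phenyl]prop-1-yn-1-yl}oxy)tri(propan-2-yl)silane | CC(C)[Si](OC#CCc1ccc(OCc2ccccc2)cc1)(C(C)C)C(C)C
F3 | step 6 | 2,6-bis[4-(benzyloxy)benzyl]-5-[2-(3-methoxyphenyl)ethyl]-3-{[tri(propan-2-yl)silyl]oxy}phenol | COc1cccc(CCc2cc(O[Si](C(C)C)(C(C)C)C(C)C)c(Cc3ccc(OCc4ccccc4)cc3)c(O)c2Cc2ccc(OCc3ccccc3)cc2)c1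
F4 | step 6 | {3-(benzyloxy)-2,4-bis[4-(benzyloxy)benzyl]-5-[2-(3-methoxyphenyl)ethyl]phenoxy}tri(propan-2-yl)silane | COc1cccc(CCc2cc(O[Si](C(C)C)(C(C)C)C(C)C)c(Cc3ccc(OCc4ccccc4)cc3)c(OCc3ccccc3)c2Cc2ccc(OCc3ccccc3)cc2)c1
F5 | step 6 | 3-(benzyloxy)-2,4-bis[4-(benzyloxy)benzyl]-5-[2-(3-methoxyphenyl)ethyl]phenol | COc1cccc(CCc2cc(O)c(Cc3ccc(OCc4ccccc4)cc3)c(OCc3ccccc3)c2Cc2ccc(OCc3ccccc3)cc2)c1
F6 | step 6 | 3-(benzyloxy)-2,4-bis[4-(benzyloxy)benzyl]-1-methoxy-5-[2-(3-methoxyphenyl)ethyl]benzene | COc1cccc(CCc2cc(OC)c(Cc3ccc(OCc4ccccc4)cc3)c(OCc3ccccc3)c2Cc2ccc(OCc3ccccc3)cc2)c1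
F7 | step 4 | 3-[4-(benzyloxy)phenyl]propanoyl chloride | O=C(Cl)CCc1ccc(OCc2ccccc2)cc1
F8 | step 4 | 3-[4-(benzyloxy)phenyl]prop-1-en-1-one | O=C=CCc1ccc(OCc2ccccc2)cc1
F9 | step 4 | 4-[4-(benzyloxy)benzyl]-3-ethoxycyclobut-2-en-1-one (racemic) | CCOC1=CC(=O)C1Cc1ccc(OCc2ccccc2)cc1
F10 | step 4 | [2-(3-methoxyphenyl)ethyl]magnesium bromide | COc1cccc(CC[Mg]Br)c1
F11 | step 4 | 4-[4-(benzyloxy)benzyl]-3-ethoxy-1-[2-(3-methoxyphenyl)ethyl]cyclobut-2-en-1-ol (mixture of diastereomers, racemic) | CCOC1=CC(O)(CCc2cccc(OC)c2)C1Cc1ccc(OCc2ccccc2)cc1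
F12 | step 5 | chloro(methoxyethynyl)zinc | COC#C[Zn]Cl
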